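Thursday's flask stood at 80 °C and Wednesday's at 50 °C, with the same charges and the same time, so temperature is the one difference to watch.

in all of them: substrate 0.050 M; partner 0.0450 M; time 4.0 min

| charge | temperature |
|---|---|
| Thursday's | 80 °C |
| Wednesday's | 50 °C |

    partner + target → over-reaction product (k1 = 0.033 M⁻¹ s⁻¹, Ea1 = 84.0 kJ mol⁻¹)
    partner → second intermediate (k2 = 0.021 s⁻¹, Ea2 = 95.0 kJ mol⁻¹)
    substrate → open intermediate (k3 = 0.052 s⁻¹, Ea3 = 105 kJ mol⁻¹)
    open intermediate + second intermediate → target (k4 = 0.19 M⁻¹ s⁻¹, Ea4 = 42.0 kJ mol⁻¹)
    (constants at 80 °C)

- the list of constants is for 80 °C, to be carried to other temperatures by the activation energies

- which flask leads in amount of target, in percent of the substrate charged ("all alike" within 1.5 percentage points) (Thursday's / Wednesday's / all alike)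
- how much target is there at the end, in percent of the substrate charged: Thursday's
- how much target is there at the end, in percent of the substrate charged: Wednesday's

I counted turnovers. For the substrate step and the partner step, the count N is the rate constant at the flask's temperature times the time, which is the number of lifetimes the step gets. For the coupling of the two intermediates, I also multiplied by the partner charge, supposing that the second intermediate stands at that full charge.

My table had three rows, each read as Thursday's against Wednesday's:

- Substrate count N_s: 12.5 against 0.451.
- Partner count N_p: 5.04 against 0.250.
- Coupling count N_c: 2.05 against 0.544.

This turnover count, rate constant at the flask's temperature times the time, was the quantity I carried forward. Reading along the rows, cooling cut the counts by factors of 27.7, 20.2 and 3.77, so the forming steps lost more than the coupling did.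

Reading down Thursday's column, both forming counts exceeded the coupling count, so coupling was the rate-limiting step there. I let it start after one partner lifetime, 47.6 s, with both intermediates at full charge. The second-order law for unequal charges then gave 1.20 as its exponential term and 60.1% target.

Reading down Wednesday's column, each count stayed below one. I therefore let both intermediates grow in step with time, which makes target grow with the cube of time, so my estimate of the target share was N_s·N_p·N_c/3, or 2.05%. That reckoning counts no depletion, so I held it as an upper estimate.

The forecast named Thursday's, with 57.5% (54% to 61%) for Thursday's and 1.45% (1.2% to 1.7%) for Wednesday's, calling the hot run “limited mainly by their bimolecular coupling”. My Thursday's figure stood above its central value but inside its range, and my Wednesday's figure stood above its range.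

The simulation gave Thursday's the lead, with 57.5% in Thursday's flask and 1.47% in Wednesday's.

The forecast held on both. Thursday's flask carried 0.708% over-reaction product at the end. In Wednesday's flask, exp(−N_s) gave 63.7% substrate left, and the flask held 63.7%. The neighbour flask, run like Wednesday's but at 65 °C, has N_s = 2.55, so exp(−N_s) gives 7.81%, and that flask held 7.8% substrate. It ended with 69.6% open intermediate and 22.3% target.

The rate constants were chosen freely; the flask was simulated.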